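Late times say most about the exchange. In these flasks the free catalyst, with partner, turns each substrate into the product of its own hand and favours the left-handed one, while the racemization catalyst may swap the two substrates. The earlier runs differ in added ligand, and the new flask lies between them.

| setting | south | north | flask |
|---|---|---|---|
| left-handed substrate | 0.010 M | 0.010 M | 0.010 M |
| right-handed substrate | 0.010 M | 0.010 M | 0.010 M |
| partner | 3 equiv | 3 equiv | 3.00 equiv |
| free catalyst | 0.47 mol% | 0.47 mol% | 0.47 mol% |
| racemization catalyst | 2 mol% | 2 mol% | 2 mol% |
| added ligand | 0.090 mM | 0.36 mM | 0.18 mM |
| remark | run made earlier | run made earlier |  |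
| time |  |  | 15 h |

| run | time / h | left-handed product / % | right-handed product / % |
|---|---|---|---|
| south | 2.50 | 13.8 | 3.2 |
| south | 5.00 | 22.1 | 5.0 |
| south | 8.00 | 28.3 | 7.0 |
| south | 10.0 | 31.8 | 8.5 |
| south | 12.0 | 35.5 | 8.5 |
| south | 15.0 | 38.2 | 10.3 |
| south | 20.0 | 41.9 | 10.8 |
| north | 1.00 | 5.2 | 0.7 |
| north | 3.00 | 12.1 | 3.3 |
| north | 5.00 | 17.2 | 5.0 |
| north | 8.00 | 23.4 | 5.6 |
| north | 10.0 | 26.7 | 6.2 |
| north | 15.0 | 33.7 | 7.4 |
| north | 20.0 | 37.6 | 9.3 |

(scatter of a reading: 0.5 percentage points)

- free catalyst is single-handed; left-handed substrate and right-handed substrate are mirror images of each other, charged as a racemate, each of them at the stated concentration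
- the numbers in the tables scatter by 0.5 percentage points (one standard deviation)
- an excess is the difference of the two amounts in percent of their sum
- an excess is below zero if the other one leads

1. left-handed product and right-handed product together, in percent of the left-handed substrate and right-handed substrate charged together, at 15 h
2. excess of left-handed product over right-handed product in the product at 15 h
3. whether the exchange between left-handed substrate and right-handed substrate keeps pace with the reaction: how far the product's excess at 15 h gets from its value without exchange to its value with instant exchange (above 80% keeps pace, below 20% hardly takes part, else lags behind)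

Turn the question round and suppose that no substrate changed hand. Each hand is half of the charge, so the substrate left of each hand is that half minus its product. Counted so from both runs together at 15.0 h, c(left-handed substrate)/c(right-handed substrate) is 0.341: call this the hand balance.

Up to 5.00 h the two runs together give left-handed over right-handed product as 3.93, a reading of the selectivity factor. The products form in that factor times the substrate ratio, so unexchanged substrates imply a late ratio of 1.34.

Between 10.0 h and 20.0 h left-handed product gained 21 percentage points over both runs. Right-handed product would have needed 16 points but gained 5.4 points, with a scatter of 0.5 points per reading. The late ratio of 3.89 is larger than the count implies and reads a substrate ratio of 0.990, so my own call is that exchange keeps pace. The same factor gives an excess of 59.4%.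

The forecast gives 45.5%, 60% and lags behind: “The fraction covered is therefore about 0.75, which means exchange substantially helps but lags behind.”

The flask gives 45.2% and 61.7%, and exchange keeps pace, 99.7% of the way.

    partner + free catalyst + left-handed substrate → free catalyst + left-handed product (k = 1.10 × 10⁵ M⁻² h⁻¹)
    partner + free catalyst + right-handed substrate → free catalyst + right-handed product (k = 26000 M⁻² h⁻¹)
    left-handed substrate + racemization catalyst ⇌ right-handed substrate + racemization catalyst, rate k3*[racemization catalyst]*[left-handed substrate] forward; the back reaction follows from the equilibrium constant (k = 1.20 × 10⁵ M⁻¹ h⁻¹)
    partner + free catalyst → spent catalyst (k = 2.80 M⁻¹ h⁻¹)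
    free catalyst + added ligand ⇌ idle complex (K = 2100 M⁻¹, k = 3600 M⁻¹ h⁻¹)

At 15.0 h the free catalyst used partner 4.2 times as fast for left-handed as for right-handed product, and each substrate stood at 27.4%, with racemization catalyst at 100%, though this flask's hand balance reads 0.325. By then free catalyst had fallen to 34.4%, beside 52.7% spent catalyst and 12.9% idle complex. In the neighbour flask with 12.0 equiv of partner the hand balance at 15.0 h falls below zero, to −0.103: its left-handed product stands at 53.8%, 3.8 points above the left-handed charge, with each substrate at 16.7%.

The data were computed with constants of no real substance, and the scatter is random.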